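**Retrosynthetic overview**

1. The cyclohexene ring (cis-fused to the methoxy-enedione; C12, C1′, C6′) is formed last by an intermolecular Diels–Alder reaction of the (12E)-labdatriene **10** with the chromonyl methoxy-benzoquinone **15**.
2. Quinone **15** comes from CAN oxidation of 5,7-dihydroxy-2′,4′,5′-trimethoxyflavone **14**, itself from phloroacetophenone **11** and acid chloride **12** (chromone ring by cyclodehydration).
3. Diene **10** comes from the C12 aldehyde **6** by two Wittig olefinations, with C7 corrected by oxidation/Luche reduction.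
4. Aldehyde **6** comes from abietic acid **1**: ring C is excised (SeO2 at C12, ozonolysis of C13=C14, α-ketol cleavage) and abietane C14 is kept as the exocyclic C17 via Weitz–Scheffer/Wharton. Rings A/B with C4, C5, C9, C10 are bought.
5. Ring order: A/B decalin (purchased) → chromone ring → quinone → cyclohexene ring (final step).

Assumption: diterpene numbering and α/β descriptors are used; the target is read as the [4+2] adduct of 7β-hydroxylabda-8(17),12E,14-trien-18-oic acid (4α-CO2H, same C4 configuration as abietic acid), absolute configuration exactly as in the given SMILES.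

---

**Diterpene branch**

**Step 1**
Reactants: **1** abietic acid
Product: **2** 12α-hydroxyabieta-7,13-dien-18-oic acid
Conditions: SeO2 (1.1 equiv), 1,4-dioxane–H2O, rt
Reagents that add atoms: selenium dioxide, O=[Se]=O
Why: Riley allylic hydroxylation (ene/[2,3] shift) goes to the ring CH2 (C12) next to the more substituted end of the 13,14-alkene with α-face delivery; the new C12 centre is sacrificial (destroyed in step 5).

**Step 2**
Reactants: **2**
Product: **3** 12α-hydroxy-13-oxo-13,14-secoabiet-7-en-14-al-18-oic acid (ring-B enal at C8; side chain C9–CH2–CH(OH)–CO–iPr)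
Conditions: O3 (1.0 equiv, Sudan Red 7B end-point), CH2Cl2–MeOH, −78 °C; then Me2S
Reagents that add atoms: ozone, [O-][O+]=O
Why: Ozonolysis should cleave the more exposed 13,14-terminus of the heteroannular diene (the site OsO4 also selects on abietates), and the enal formed is deactivated toward further ozone; no stereocentre is made or disturbed.

**Step 3**
Reactants: **3**
Product: **4** 7α,8α-epoxy-12α-hydroxy-13-oxo-13,14-secoabietan-14-al-18-oic acid
Conditions: 30% H2O2, Na2CO3 (pH ≈ 9–10), MeOH–H2O, 0 °C
Reagents that add atoms: hydrogen peroxide, OO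
Why: Weitz–Scheffer nucleophilic epoxidation touches only the electron-poor enal, HOO⁻ adding axially at C7 from the open α-face (anti to C20); the face is not critical because C8 becomes sp2 in step 4 and C7 is reset in steps 8–9.

**Step 4**
Reactants: **4**
Product: **5** 7α,12α-dihydroxy-13-oxo-13,14-secoabiet-8(14)-en-18-oic acid (exocyclic C8=CH2; abietane C14 = labdane C17 from here on)
Conditions: N2H4·H2O (2 equiv), AcOH (cat.), MeOH, 0 °C → rt
Reagents that add atoms: none
Why: Wharton transposition: the epoxy-aldehyde hydrazone loses N2 to give the exocyclic methylene and the C7 alcohol with retention of the epoxide C7–O bond (7α-OH); the hindered isopropyl ketone condenses slowly and any hydrazone is hydrolysed on acidic work-up.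

**Step 5**
Reactants: **5**
Product: **6** 7α-hydroxy-12-oxo-13,14,15,16-tetranorlabd-8(17)-en-18-oic acid (C9–CH2–CHO)
Conditions: H5IO6 (1.5 equiv), THF–H2O, 0 °C → rt
Reagents that add atoms: none
Why: Malaprade-type periodate cleavage of the α-ketol releases the C12 aldehyde and isobutyric acid; the allylic alcohol and 1,1-disubstituted alkene are inert and no stereocentre is affected.

**Step 6**
Reactants: **6**
Product: **7** (12E)-7α-hydroxy-14-oxo-15-norlabda-8(17),12-dien-18-oic acid
Conditions: Ph3P=C(Me)CHO (2 equiv), PhMe, 80 °C
Reagents that add atoms: 2-(triphenylphosphoranylidene)propanal, CC(C=O)=P(c1ccccc1)(c1ccccc1)c1ccccc1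
Why: Wittig olefination with a formyl-stabilised ylide gives the (E)-trisubstituted enal under thermodynamic control, and the product enal reacts much more slowly than the saturated aldehyde; free OH and CO2H are tolerated.

**Step 7**
Reactants: **7**
Product: **8** 7α-hydroxylabda-8(17),12E,14-trien-18-oic acid
Conditions: Ph3PCH3Br / KOtBu (4.5 equiv each), THF, 0 °C → rt
Reagents that add atoms: methyltriphenylphosphonium bromide, C[P+](c1ccccc1)(c1ccccc1)c1ccccc1.[Br-]
Why: Wittig methylenation (1,2-addition to the enal) completes the 12E,14-diene; excess ylide covers deprotonation of CO2H/OH and the E-olefin is untouched.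

**Step 8**
Reactants: **8**
Product: **9** 7-oxolabda-8(17),12E,14-trien-18-oic acid
Conditions: Dess–Martin periodinane, NaHCO3, CH2Cl2, 0 °C (used directly)
Reagents that add atoms: none
Why: Dess–Martin oxidation of the only alcohol (allylic, axial 7α-OH) gives the exocyclic enone under buffered, non-isomerising conditions and erases the wrong C7 configuration.

**Step 9**
Reactants: **9**
Product: **10** 7β-hydroxylabda-8(17),12E,14-trien-18-oic acid
Conditions: NaBH4, CeCl3·7H2O, MeOH, −78 → −40 °C
Reagents that add atoms: none
Why: Luche 1,2-reduction: hydride attacks C7 axially from the α-face (only H-5α/H-9α are 1,3-diaxial), giving the equatorial 7β-alcohol under control of the trans-decalin, without touching diene or acid.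

**Quinone branch**

**Step 10**
Reactants: **11** 2′,4′,6′-trihydroxyacetophenone (dried); **12** 2,4,5-trimethoxybenzoyl chloride
Product: **13** 1-(2,4,6-trihydroxyphenyl)-3-(2,4,5-trimethoxyphenyl)propane-1,3-dione
Conditions: LiHMDS (4.2 equiv), THF, −78 → −10 °C; add **12**, −78 °C → rt; aq. HCl
Reagents that add atoms: none (both carbon fragments are the reactants)
Why: Cushman polyanion acylation (Baker–Venkataraman-type C-acylation): the lithium phenoxide/enolate tetra-anion is acylated at the enolate carbon, so no phenol protection is needed.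

**Step 11**
Reactants: **13**
Product: **14** 5,7-dihydroxy-2-(2,4,5-trimethoxyphenyl)-4H-chromen-4-one
Conditions: AcOH, H2SO4 (cat.), 95 °C
Reagents that add atoms: none
Why: Acid-catalysed cyclodehydration of the o-hydroxyaryl 1,3-diketone (end of the Baker–Venkataraman flavone synthesis) closes the chromone ring.

**Step 12**
Reactants: **14**
Product: **15** 2-(5,7-dihydroxy-4-oxo-4H-chromen-2-yl)-5-methoxy-1,4-benzoquinone
Conditions: CAN (2.5–3 equiv), MeCN–H2O, 0 °C, 15 min; used at once
Reagents that add atoms: water, O (quinone oxygens come from water; two MeOH are lost)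
Why: CAN oxidative demethylation of the para-related 2′,5′-dimethoxy pair of the electron-rich B ring gives the 1,4-quinone with 4′-OMe retained, the carbonyl-deactivated 5,7-dihydroxychromone being much harder to oxidise.

**Key step**

**Step 13**
Reactants: **10** 7β-hydroxylabda-8(17),12E,14-trien-18-oic acid; **15** chromonyl methoxybenzoquinone (1.3 equiv)
Product: **16** dichrostachine E (isolated from the cis-fused adduct mixture by preparative RP-HPLC)
Conditions: PhMe–1,4-dioxane (2:1), BHT (cat.), 70 °C, dark, Ar, 24–48 h; no Lewis acid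
Reagents that add atoms: none
Why: Intermolecular Diels–Alder reaction: the methoxy-bearing quinone C=C is a deactivated vinylogous ester, so the chromonyl-substituted C=C is the dienophile and bonds through the unsubstituted termini first (C15–C6′), which puts C12 on the chromonyl carbon; suprafacial addition fixes the cis ring fusion, while the target's C12/C1′ relationship (C11 syn to the chromone) requires the chromonyl-endo/enedione-exo approach to the 12E-diene on the C12 Re face (anti to the decalin), which is not the mode the endo rule favours, so uncatalysed, apolar, warm conditions are used to weaken the enedione-endo preference and the target is separated from its diastereomers.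

---

**Compound list**

| No. | Name | SMILES | Role |
|---|---|---|---|
| 1 | Abietic acid | CC(C)C1=CC2=CC[C@@H]3[C@@]([C@H]2CC1)(CCC[C@@]3(C)C(=O)O)C | starting material |
| 2 | 12α-Hydroxyabietic acid | CC(C)C1=CC2=CC[C@@H]3[C@@]([C@H]2C[C@@H]1O)(CCC[C@@]3(C)C(=O)O)C | intermediate |
| 3 | 12α-Hydroxy-13-oxo-13,14-secoabiet-7-en-14-al-18-oic acid | O=CC1=CC[C@@H]2[C@](C)(CCC[C@@]2(C)C(=O)O)[C@H]1C[C@H](O)C(=O)C(C)C | intermediate |
| 4 | 7α,8α-Epoxide of 3 | O=C[C@@]12O[C@@H]1C[C@@H]3[C@](C)(CCC[C@@]3(C)C(=O)O)[C@H]2C[C@H](O)C(=O)C(C)C | intermediate |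
| 5 | 7α,12α-Dihydroxy-13-oxo-13,14-secoabiet-8(14)-en-18-oic acid | C=C1[C@H](O)C[C@@H]2[C@](C)(CCC[C@@]2(C)C(=O)O)[C@H]1C[C@H](O)C(=O)C(C)C | intermediate |
| 6 | 7α-Hydroxy-12-oxo-13,14,15,16-tetranorlabd-8(17)-en-18-oic acid | C=C1[C@H](O)C[C@@H]2[C@](C)(CCC[C@@]2(C)C(=O)O)[C@H]1CC=O | intermediate |
| 7 | (12E)-7α-Hydroxy-14-oxo-15-norlabda-8(17),12-dien-18-oic acid | C=C1[C@H](O)C[C@@H]2[C@](C)(CCC[C@@]2(C)C(=O)O)[C@H]1C/C=C(\C)C=O | intermediate |
| 8 | 7α-Hydroxylabda-8(17),12E,14-trien-18-oic acid | C=C1[C@H](O)C[C@@H]2[C@](C)(CCC[C@@]2(C)C(=O)O)[C@H]1C/C=C(\C)C=C | intermediate |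
| 9 | 7-Oxolabda-8(17),12E,14-trien-18-oic acid | C=C1C(=O)C[C@@H]2[C@](C)(CCC[C@@]2(C)C(=O)O)[C@H]1C/C=C(\C)C=C | intermediate |
| 10 | 7β-Hydroxylabda-8(17),12E,14-trien-18-oic acid | C=C1[C@@H](O)C[C@@H]2[C@](C)(CCC[C@@]2(C)C(=O)O)[C@H]1C/C=C(\C)C=C | intermediate (diene) |
| 11 | 2′,4′,6′-Trihydroxyacetophenone | CC(=O)c1c(O)cc(O)cc1O | starting material |
| 12 | 2,4,5-Trimethoxybenzoyl chloride | COc1cc(OC)c(OC)cc1C(Cl)=O | starting material |
| 13 | 1-(2,4,6-Trihydroxyphenyl)-3-(2,4,5-trimethoxyphenyl)propane-1,3-dione | COc1cc(OC)c(OC)cc1C(=O)CC(=O)c1c(O)cc(O)cc1O | intermediate |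
| 14 | 5,7-Dihydroxy-2′,4′,5′-trimethoxyflavone | COc1cc(OC)c(OC)cc1-c1cc(=O)c2c(O)cc(O)cc2o1 | intermediate |
| 15 | 2-(5,7-Dihydroxy-4-oxo-4H-chromen-2-yl)-5-methoxy-1,4-benzoquinone | O=C1C=C(OC)C(=O)C=C1c1cc(=O)c2c(O)cc(O)cc2o1 | intermediate (dienophile) |
| 16 | Dichrostachine E | C=C1[C@@H](O)C[C@@H]2[C@](C)(CCC[C@@]2(C)C(=O)O)[C@H]1C[C@@H]1C(C)=CC[C@H]2C(=O)C(OC)=CC(=O)[C@@]12c1cc(=O)c2c(O)cc(O)cc2o1 | target |

---

**Totals:** 13 steps; longest linear sequence 10 (steps 1–9, then 13); the quinone branch is 3 steps.

**Three steps most likely to fail, with fallbacks**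

1. **Step 13 (Diels–Alder selectivity).** Regiochemistry and cis-fusion are secure, but the target needs the chromonyl-endo mode, whereas the endo rule favours the enedione-endo adducts (C11 anti to the chromone). Facial control from C9 is also remote, so **16** may be a minor isomer needing HPLC.
   *Fallback:* make the (12Z)-triene from **6** (Still–Gennari Z-olefination, DIBAL-H, MnO2, Wittig methylenation; C7 inversion as before) and run the cycloaddition at 12–15 kbar. With the Z-diene, C11 sits "inside" and the normal enedione-endo transition state delivers the required C12/C1′ relationship.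

2. **Step 2 (ozonolysis site selectivity).** The allylic 12-OH may erode the preference for C13=C14 over C7=C8, and the ketol is base-sensitive in steps 3–4.
   *Fallback:* reverse the order. Cleave ring C of abietic acid itself (OsO4/NMO, then Pb(OAc)4; 13,14-selective), run Weitz–Scheffer/Wharton on the simple keto-enal, then unmask C12 by kinetic enolate hydroxylation of the isopropyl ketone (LDA, Davis oxaziridine) followed by periodate cleavage.

3. **Step 12 (CAN oxidation of the unprotected flavone).** Over-oxidation, o-quinone formation or decomposition of the phenol-bearing quinone are possible.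
   *Fallback:* build the B ring as 2′,5′-bis(benzyloxy)-4′-methoxy (same acylation/cyclisation with 2,5-bis(benzyloxy)-4-methoxybenzoyl chloride), hydrogenolyse to the hydroquinone flavone, and oxidise it with Ag2O in the presence of diene **10** so the quinone is trapped as it forms (domino oxidation/Diels–Alder).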